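**Plan**
- Retrosynthesis: the 5-OH goes back to a 5-OMe and the 2'-OMe to a 2'-OH. Ring B is then cut at C1'–C2' and C5'–C6', the ethynyl group is cut back to a C2 aldehyde, and ring C is opened at O1–C2, C2–C3 and C4–C4a.
- Enabling feature: ring B carries three contiguous oxygens on C2', C3' and C4' beside the two CH carbons C5' and C6', and C1' is bonded to C2 of the pyranone. This maps onto a 1,2,3-trioxygenated butadiene plus an ethynyl group already sitting on C2.
- Forward order: ring A is bought. Ring C is closed onto it (Friedel–Crafts acylation, Claisen condensation, cyclodehydration) and the C2 aldehyde is homologated to the alkyne. The diene is made separately in three steps.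
- Ring B is formed last by [4+2] addition and aromatisation, followed by O-methylation at C2' and chelation-directed demethylation at C5.
- Stereochemistry: the target has no stereocentre. The sp3 centres that appear in the cycloadduct are erased on aromatisation, and the alkene geometries of the diene precursors are immaterial.

Key step: step 7

Assumption: the three starting materials, the LiN(iPr)2 solution and the Ohira–Bestmann reagent are bought; the diene is used as its geometric mixture, because its ketene acetal carbon ends as an sp2 ring carbon.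

**Route**

Step 1
Reactants: 1 1,2,3,5-tetramethoxybenzene
Product: 4 1-(2-hydroxy-3,4,6-trimethoxyphenyl)ethanone, via tetramethoxyacetophenone 2 (not isolated), via aluminium phenoxide 3 (not isolated)
Conditions: AcCl, AlCl3, Et2O, 0 °C to rt; aq HCl
Reagents that add atoms: acetyl chloride, CC(=O)Cl
Why: Friedel–Crafts acylation at one of the two equivalent free positions, after which AlCl3 chelated to the new carbonyl cleaves the more crowded ortho methoxy group (the one flanked by a second OMe), a known chelation-directed demethylation of this substitution pattern.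

Step 2
Reactants: 4 1-(2-hydroxy-3,4,6-trimethoxyphenyl)ethanone; 5 ethyl diethoxyacetate
Product: 8 5,7,8-trimethoxy-4-oxo-4H-chromene-2-carbaldehyde, via diketone 6 (not isolated), via acetal chromone 7 (not isolated)
Conditions: NaH, THF, reflux; then AcOH, aq HCl, 90 °C
Reagents that add atoms: water, O
Why: Claisen condensation of the ketone enolate with the activated α,α-dialkoxy ester gives the 1,3-diketone, and acid then closes ring C by cyclodehydration and hydrolyses the acetal to the aldehyde.

Step 3
Reactants: 8 5,7,8-trimethoxy-4-oxo-4H-chromene-2-carbaldehyde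
Product: 9 2-ethynyl-5,7,8-trimethoxy-4H-chromen-4-one
Conditions: dimethyl (1-diazo-2-oxopropyl)phosphonate, K2CO3, MeOH, 0 °C to rt
Reagents that add atoms: dimethyl (1-diazo-2-oxopropyl)phosphonate, CC(=O)C(=[N+]=[N-])P(=O)(OC)OC
Why: Seyferth–Gilbert homologation in its Ohira–Bestmann form should convert the aldehyde into the terminal alkyne under carbonate conditions mild enough for the pyranone.

Step 4
Reactants: 10 methyl methoxyacetate
Product: 12 methyl 2-methoxy-3-oxobutanoate (racemic), via lithium enolate 11 (not isolated)
Conditions: LiN(iPr)2, THF, −78 °C; AcCl (0.5 equiv), −78 °C; cold aq HCl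
Reagents that add atoms: acetyl chloride, CC(=O)Cl
Why: Claisen-type C-acylation of a preformed lithium ester enolate by an acid chloride; two equivalents of enolate are used because the more acidic β-keto ester consumes the second one.

Step 5
Reactants: 12 methyl 2-methoxy-3-oxobutanoate
Product: 14 methyl 2,3-dimethoxybut-2-enoate (E/Z mixture), via dimethyl ketal 13 (not isolated)
Conditions: HC(OMe)3, cat. H2SO4, MeOH, rt; then distillation from cat. TsOH
Reagents that add atoms: trimethyl orthoformate, COC(OC)OC
Why: acid-catalysed ketalisation by the orthoester and loss of methanol give the enol methyl ether, as in the standard preparation of 3-methoxycrotonates; every alkene isomer leads to the same dienolate in the next step.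

Step 6
Reactants: 14 methyl 2,3-dimethoxybut-2-enoate
Product: 16 1,2,3-trimethoxy-1-(trimethylsilyloxy)buta-1,3-diene (ketene acetal geometry mixed), via lithium dienolate 15 (not isolated)
Conditions: LiN(iPr)2, THF, −78 °C; TMSCl, −78 °C to rt; filtration and concentration under argon
Reagents that add atoms: chlorotrimethylsilane, C[Si](C)(C)Cl
Why: kinetic γ-deprotonation of the β-methoxy enoate gives the extended dienolate, which the hard silyl chloride traps on oxygen, the standard preparation of 1-alkoxy-1-silyloxy dienes.

Step 7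
Reactants: 9 2-ethynyl-5,7,8-trimethoxy-4H-chromen-4-one; 16 1,2,3-trimethoxy-1-(trimethylsilyloxy)buta-1,3-diene
Product: 19 2-(2-hydroxy-3,4-dimethoxyphenyl)-5,7,8-trimethoxy-4H-chromen-4-one, via cycloadduct 17 (not isolated), via dienone 18 (not isolated)
Conditions: 16 (3 equiv), toluene, 100 °C, sealed tube; then 1 M aq HCl, THF, rt
Reagents that add atoms: none
Why: Proposed new method: the CH2 terminus of the vinylogous silyl ketene acetal 16 is its most nucleophilic carbon and the terminal alkyne carbon of 9 is the electrophilic end of the O=C4–C3=C2–C≡C acceptor, so an asynchronous [4+2] addition should form C5'–C6' first and then join the ketene acetal carbon to the internal alkyne carbon (C1'–C2'), giving the 1,4-cyclohexadiene 17. The closest known reaction type is the Diels–Alder benzannulation of 1-alkoxy-1-silyloxybutadienes with alkynoates and ynones; what is new is an alkyne activated only through the pyranone C2=C3 relay. Ring B closes as a six-membered carbocycle by intermolecular [4+2] cycloaddition across the alkyne. Aqueous acid then cleaves the O–Si bond, the hemiketal loses methanol to give the cross-conjugated dienone 18, and enolisation towards C5'H2 aromatises it to the phenol 19. The only new stereocentre, the ketal carbon of 17, is racemic and is erased on aromatisation. The step needs the ketal carbon to end on C1' and the alkyne, not C2=C3, to act as dienophile: the matched terminal polarities secure the first, the second follows because C2=C3 is an oxygen-donor-deactivated vinylogous ester bond with a fully substituted C2, and the 5-methyl ether leaves no acidic OH to quench the diene.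

Step 8
Reactants: 19 2-(2-hydroxy-3,4-dimethoxyphenyl)-5,7,8-trimethoxy-4H-chromen-4-one
Product: 20 5,7,8-trimethoxy-2-(2,3,4-trimethoxyphenyl)-4H-chromen-4-one
Conditions: MeI, K2CO3, acetone, reflux
Reagents that add atoms: iodomethane, CI
Why: Williamson O-methylation of the only free phenol.

Step 9
Reactants: 20 5,7,8-trimethoxy-2-(2,3,4-trimethoxyphenyl)-4H-chromen-4-one
Product: 22 serpyllin (5-hydroxy-7,8-dimethoxy-2-(2,3,4-trimethoxyphenyl)-4H-chromen-4-one), via boron chelate 21 (not isolated)
Conditions: BCl3 (1.5 equiv), CH2Cl2, −78 to 0 °C; then H2O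
Reagents that add atoms: none
Why: BCl3 chelates between the C4 carbonyl and the peri 5-methoxy oxygen, so chloride should cleave only that methyl group, the chelation-directed selective demethylation established for 5-methoxyflavones, while the other five aryl methyl ethers stay.

**Compound list**

1 | 1,2,3,5-tetramethoxybenzene | COc1cc(OC)c(OC)c(OC)c1 | starting material
2 | 1-(2,3,4,6-tetramethoxyphenyl)ethanone | CC(=O)c1c(OC)c(OC)c(OC)cc1OC | intermediate
3 | dichloroaluminium 2-acetyl-3,5,6-trimethoxyphenoxide | CC(=O)c1c(O[Al](Cl)Cl)c(OC)c(OC)cc1OC | intermediate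
4 | 1-(2-hydroxy-3,4,6-trimethoxyphenyl)ethanone | CC(=O)c1c(O)c(OC)c(OC)cc1OC | intermediate
5 | ethyl diethoxyacetate | CCOC(=O)C(OCC)OCC | starting material
6 | 4,4-diethoxy-1-(2-hydroxy-3,4,6-trimethoxyphenyl)butane-1,3-dione | CCOC(OCC)C(=O)CC(=O)c1c(O)c(OC)c(OC)cc1OC | intermediate
7 | 2-(diethoxymethyl)-5,7,8-trimethoxy-4H-chromen-4-one | CCOC(OCC)c1cc(=O)c2c(OC)cc(OC)c(OC)c2o1 | intermediate
8 | 5,7,8-trimethoxy-4-oxo-4H-chromene-2-carbaldehyde | O=Cc1cc(=O)c2c(OC)cc(OC)c(OC)c2o1 | intermediate
9 | 2-ethynyl-5,7,8-trimethoxy-4H-chromen-4-one | C#Cc1cc(=O)c2c(OC)cc(OC)c(OC)c2o1 | intermediate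
10 | methyl methoxyacetate | COCC(=O)OC | starting material
11 | lithium 1,2-dimethoxyethen-1-olate (geometry not defined) | [Li+].[O-]C(OC)=COC | intermediate
12 | methyl 2-methoxy-3-oxobutanoate (racemic) | COC(C(C)=O)C(=O)OC | intermediate
13 | methyl 2,3,3-trimethoxybutanoate (racemic) | COC(C(=O)OC)C(C)(OC)OC | intermediate
14 | methyl 2,3-dimethoxybut-2-enoate (E/Z mixture) | COC(=O)C(OC)=C(C)OC | intermediate
15 | lithium 1,2,3-trimethoxybuta-1,3-dien-1-olate (geometry not defined) | [Li+].[O-]C(OC)=C(OC)C(=C)OC | intermediate
16 | 1,2,3-trimethoxy-1-(trimethylsilyloxy)buta-1,3-diene (geometric mixture) | C=C(OC)C(OC)=C(OC)O[Si](C)(C)C | intermediate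
17 | 5,7,8-trimethoxy-2-[4,5,6-trimethoxy-6-(trimethylsilyloxy)cyclohexa-1,4-dien-1-yl]-4H-chromen-4-one (racemic) | COC1=C(OC)C(OC)(O[Si](C)(C)C)C(=CC1)c1cc(=O)c2c(OC)cc(OC)c(OC)c2o1 | intermediate
18 | 2-(4,5-dimethoxy-6-oxocyclohexa-1,4-dien-1-yl)-5,7,8-trimethoxy-4H-chromen-4-one | COC1=C(OC)C(=O)C(=CC1)c1cc(=O)c2c(OC)cc(OC)c(OC)c2o1 | intermediate
19 | 2-(2-hydroxy-3,4-dimethoxyphenyl)-5,7,8-trimethoxy-4H-chromen-4-one (2'-hydroxy-5,7,8,3',4'-pentamethoxyflavone) | COc1ccc(-c2cc(=O)c3c(OC)cc(OC)c(OC)c3o2)c(O)c1OC | intermediate
20 | 5,7,8-trimethoxy-2-(2,3,4-trimethoxyphenyl)-4H-chromen-4-one | COc1ccc(-c2cc(=O)c3c(OC)cc(OC)c(OC)c3o2)c(OC)c1OC | intermediate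
21 | 5-(dichloroboryloxy)-7,8-dimethoxy-2-(2,3,4-trimethoxyphenyl)-4H-chromen-4-one | COc1ccc(-c2cc(=O)c3c(OB(Cl)Cl)cc(OC)c(OC)c3o2)c(OC)c1OC | intermediate
22 | serpyllin, 5-hydroxy-7,8-dimethoxy-2-(2,3,4-trimethoxyphenyl)-4H-chromen-4-one | COc1ccc(-c2cc(=O)c3c(O)cc(OC)c(OC)c3o2)c(OC)c1OC | target

**Step count**

Total: 9 steps. Longest linear sequence: 6 steps (1, 2, 3, 7, 8, 9; the diene branch 4, 5, 6, 7, 8, 9 is equally long).

**Steps most likely to fail**

Step 7. The vinylogously activated alkyne may react too slowly at temperatures the diene tolerates, so that the diene decomposes first, or the ketene acetal may add to C2 of the pyranone instead of undergoing cycloaddition. The fallback uses known flavone chemistry and sets out from 4. Claisen–Schmidt condensation of 4 with 2,3,4-trimethoxybenzaldehyde (KOH, EtOH, rt) should give (E)-1-(2-hydroxy-3,4,6-trimethoxyphenyl)-3-(2,3,4-trimethoxyphenyl)prop-2-en-1-one F1. Oxidative cyclisation of this chalcone with catalytic I2 in DMSO at 130 °C should close ring C and deliver 20, where the route is rejoined before step 9.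

Step 3. Methoxide may open the pyranone ring of the electrophilic aldehyde or add in conjugate fashion to the newly formed alkyne. The fallback sets out from 8 and avoids methanol. Wittig bromomethylenation with Ph3P=CHBr (from (bromomethyl)triphenylphosphonium bromide and KOtBu, THF, −78 °C) should give (Z)-2-(2-bromoethenyl)-5,7,8-trimethoxy-4H-chromen-4-one F2. Anti-elimination of HBr with Bu4NF in DMF should then return to 9.

Step 6. The amide base may add to the ester, silylation may occur on carbon, or the very electron-rich diene may hydrolyse or rearrange during isolation. The fallback sets out from 12 and avoids strong base. Double soft enolisation with TMSOTf and Et3N (Et2O, 0 °C) should give 1,2-dimethoxy-1,3-bis(trimethylsilyloxy)buta-1,3-diene F3. Heated with 9 as in step 7, this should give 2-[5,6-dimethoxy-4,6-bis(trimethylsilyloxy)cyclohexa-1,4-dien-1-yl]-5,7,8-trimethoxy-4H-chromen-4-one F4. Acid work-up should convert it into 2-(2,4-dihydroxy-3-methoxyphenyl)-5,7,8-trimethoxy-4H-chromen-4-one F5. Methylation of both phenols (MeI, K2CO3, acetone) comes back to the route at 20.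

**Further compounds**

F1 | step 7 | (E)-1-(2-hydroxy-3,4,6-trimethoxyphenyl)-3-(2,3,4-trimethoxyphenyl)prop-2-en-1-one | COc1ccc(/C=C/C(=O)c2c(O)c(OC)c(OC)cc2OC)c(OC)c1OC
F2 | step 3 | (Z)-2-(2-bromoethenyl)-5,7,8-trimethoxy-4H-chromen-4-one | Br/C=C\c1cc(=O)c2c(OC)cc(OC)c(OC)c2o1
F3 | step 6 | 1,2-dimethoxy-1,3-bis(trimethylsilyloxy)buta-1,3-diene | C=C(O[Si](C)(C)C)C(OC)=C(OC)O[Si](C)(C)C
F4 | step 6 | 2-[5,6-dimethoxy-4,6-bis(trimethylsilyloxy)cyclohexa-1,4-dien-1-yl]-5,7,8-trimethoxy-4H-chromen-4-one (racemic) | COC1(O[Si](C)(C)C)C(OC)=C(O[Si](C)(C)C)CC=C1c1cc(=O)c2c(OC)cc(OC)c(OC)c2o1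
F5 | step 6 | 2-(2,4-dihydroxy-3-methoxyphenyl)-5,7,8-trimethoxy-4H-chromen-4-one | COc1c(O)ccc(-c2cc(=O)c3c(OC)cc(OC)c(OC)c3o2)c1O
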